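The small charge, 18 mM of X on Tuesday, gives me the number for this flask. Here cX starts at 37 mM, D is held at 15 mM, and X turns into E. I work with the fraction of X left, not with the E made. Tuesday's last reading leaves 33.4 % at 3.00 min. So the decay constant, minus the ln of the fraction left divided by the time, reads 0.366 /min; this is a pseudo-first-order constant. Wednesday's run reads lower, 0.323 /min, but Tuesday's charge lies nearer to this flask's, so I keep Tuesday's.

| setting | Tuesday's | Wednesday's | flask |
|---|---|---|---|
| X | 18 mM | 74 mM | 37 mM |
| D | 15 mM (held) | 15 mM (held) | 15 mM (held) |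
| remark | run made earlier | run made earlier |  |
| time |  |  | 5.0 min |

- Tuesday's (time / min: X / %, E / %): 0.200: 95.4, 4.1; 0.667: 80.7, 19.8; 1.00: 71.5, 30.1; 1.50: 59.1, 40.4; 2.50: 40.9, 59.2; 3.00: 33.4, 66.4
- Wednesday's (time / min: X / %, E / %): 0.250: 95.2, 5.5; 0.417: 89.7, 10.5; 0.667: 82.5, 16.8; 1.00: 75.0, 24.6; 2.00: 54.4, 45.9; 3.00: 38.0, 61.2

(readings scatter by 0.5 percentage points)

* part of the X that has reacted at 5.0 min
* share of the unused L that is free and not bound as Q, at 5.0 min

- at the start none of D is in solution
- the earlier runs do not show how much of L is bound; that part of a forecast is a guess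

At 5.0 min I reckon 16.1 % of X left in this flask, so 83.9 % reacted. Leave D alone: both constants were read at 15 mM. The runs do not show bound L, so any free share is a guess.

The forecast gives 83 % and 95 %, holding that “Q stays small and L acts catalytically”. The flask gives 83.7 % and 32.1 %.

    D ⇌ L, rate k1*(csat - [L]) (kL = 0.200 /s)
    X + L → Z + E (k = 0.440 /M/s)
    L + Z ⇌ Q, settled at all times (K = 1.30 × 10⁵ /M)

In this flask at 5.00 min, 16.3 % of X stands left, against my 16.1 %. The X reacted by my fraction is 31.0 mM, and cQ stands at 30.9 mM beside cL at 14.6 mM. The neighbouring flask has 15 mM of X, and the same constant again leaves 16.1 %, where it shows 15.1 %. Its reacted X comes to 12.6 mM, and its cQ stands at 12.7 mM. Taking cL as 15 mM, I get a free share of 54.4 % in that neighbour, which shows 53.8 %.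

The earlier runs and the new flask come from a simulation for substances that don't exist, noise included.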